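Locants: ring B sp3 carbons are C1 (side chain), C2, C3, C4 (methyl); ring A runs C4a, C5-OH, C6-OH, C7-CO2H, C8-H, C8a; the chain is C11 (methine on C1), C12 (CH2OAc), C13–C15, C16 (CHMe), C17 (CH2OH).
Enabling feature: C4 of ring B is a benzylic methine on C4a whose only extra substituent is methyl. It is therefore the Markovnikov H/Cu adduct of a C4a vinyl group, and C3 ends the two-carbon arm on C1. Ring B is cut at C3–C4 (vinylarene plus primary bromide).
Further cuts: C4a–C4 (vinylation of a C4a chloride), C1–C11 (allylic substitution of an aryl vinyl carbinol by the enamine of the C11–C17 aldehyde), C8a–C1 (arylmagnesium plus acrolein), C7–CO2 (aryllithium plus Boc2O), C14–C15 (Grignard cross-coupling).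
Forward: ring A is bought as catechol acetonide and loaded in the order C4a-Cl, C7-CO2t-Bu, C8a-Br, C8a-carbinol. The chain is joined at C1–C11, the C2=C3 vinyl becomes the bromoethyl arm, the C4a vinyl is installed, and ring B closes last. Four finishing steps follow.
Stereochemistry: C16 comes from (R)-3-bromo-2-methylpropan-1-ol. C1 (iridium ligand) and C11 (amine) are set in one dual-catalytic step. C4 is set by DTBM-SEGPHOS in the ring closure.
Key step: step 14

Assumption: the catalyst antipodes are assigned by analogy with their behaviour on simple substrates ((R)-prolinol ether gives 11S, (R)-phosphoramidite gives 1S, (R)-DTBM-SEGPHOS gives 4R); each centre is under catalyst control, so an inverted sense would be met by taking the other antipode of that catalyst alone.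
Remark: catalyst-bound turnover species (enamine, allyliridium, alkylcopper, arylpalladium) are described in the Why lines and are not numbered; carbinol 9 is racemic.

Step 1
Reactants: 1 2,2-dimethyl-1,3-benzodioxole (catechol acetonide)
Product: 3 4-chloro-2,2-dimethyl-1,3-benzodioxole, via 4-lithio acetonide 2 (not isolated)
Conditions: n-BuLi, TMEDA, Et2O, 0 °C to rt; C2Cl6, THF, −78 °C to rt
Reagents that add atoms: hexachloroethane, ClC(Cl)(Cl)C(Cl)(Cl)Cl
Why: Directed ortho-metalation; the ring oxygen acidifies and coordinates at the adjacent C–H (future C4a), the quaternary C2 of the dioxole has no proton to lose, and the aryllithium takes chlorine from C2Cl6.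

Step 2
Reactants: 3 4-chloro-2,2-dimethyl-1,3-benzodioxole
Product: 5 tert-butyl 7-chloro-2,2-dimethyl-1,3-benzodioxole-4-carboxylate, via 7-chloro-4-lithio acetonide 4 (not isolated)
Conditions: s-BuLi, TMEDA, THF, −78 °C; cannulation into Boc2O, THF, −78 °C to rt; H2O
Reagents that add atoms: di-tert-butyl dicarbonate, CC(C)(C)OC(=O)OC(=O)OC(C)(C)C
Why: Second directed ortho-metalation; the remaining oxygen-flanked C–H (future C7) is more acidic than the one beside chlorine, chlorine does not exchange with s-BuLi at −78 °C, and inverse quench with Boc2O stops at the hindered tert-butyl ester.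

Step 3
Reactants: 5 tert-butyl 7-chloro-2,2-dimethyl-1,3-benzodioxole-4-carboxylate
Product: 6 tert-butyl 6-bromo-7-chloro-2,2-dimethyl-1,3-benzodioxole-4-carboxylate
Conditions: Br2, NaOAc, AcOH, rt, dark
Reagents that add atoms: bromine, BrBr
Why: Electrophilic aromatic bromination; C6 of the benzodioxole (future C8a) is para to a ring oxygen, ortho to chlorine and meta to the ester, attack at C5 would put positive charge on the ester-bearing carbon beside the bulky ester, and NaOAc removes HBr so acetonide and tert-butyl ester survive.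

Step 4
Reactants: 6 tert-butyl 6-bromo-7-chloro-2,2-dimethyl-1,3-benzodioxole-4-carboxylate; 7 acrolein
Product: 9 tert-butyl 7-chloro-6-(1-hydroxyprop-2-en-1-yl)-2,2-dimethyl-1,3-benzodioxole-4-carboxylate (racemic), via arylmagnesium chloride 8 (not isolated)
Conditions: i-PrMgCl·LiCl, THF, −20 °C; 7, −40 to −10 °C; H2O
Reagents that add atoms: none
Why: Halogen–magnesium exchange takes the bromide and leaves the chloride, the tert-butyl ester tolerates the arylmagnesium in the cold, and Grignard 1,2-addition to acrolein forms C8a–C1 as a racemic carbinol whose configuration is erased in step 8.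

Step 5
Reactants: 10 (R)-3-bromo-2-methylpropan-1-ol
Product: 11 (R)-[(3-bromo-2-methylpropoxy)methyl]benzene
Conditions: BnOC(=NH)CCl3, TfOH (cat.), CH2Cl2/cyclohexane, 0 °C to rt
Reagents that add atoms: benzyl 2,2,2-trichloroacetimidate, N=C(OCc1ccccc1)C(Cl)(Cl)Cl
Why: Acid-catalysed O-benzylation with the imidate avoids an alkoxide that would close to an oxetane or displace bromide, and the stereocentre (future C16) is not touched.

Step 6
Reactants: 11 (R)-[(3-bromo-2-methylpropoxy)methyl]benzene; 12 2-(3-chloropropyl)-1,3-dioxolane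
Product: 14 (S)-2-[6-(benzyloxy)-5-methylhexyl]-1,3-dioxolane, via dioxolanylpropyl Grignard reagent 13 (not isolated)
Conditions: 12, Mg, THF, reflux; then 11, Li2CuCl4 (5 mol %), NMP, THF, 0 °C to rt
Reagents that add atoms: none
Why: Copper-catalysed sp3–sp3 cross-coupling of a primary bromide with a primary Grignard reagent forms C14–C15 one carbon away from C16, whose geometry is kept (the descriptor becomes S by priority change only).

Step 7
Reactants: 14 (S)-2-[6-(benzyloxy)-5-methylhexyl]-1,3-dioxolane
Product: 15 (S)-7-(benzyloxy)-6-methylheptanal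
Conditions: 1 M HCl, THF, rt
Reagents that add atoms: water, O
Why: Acid hydrolysis of the dioxolane releases the C12 aldehyde, the benzyl ether is inert, and C16 is remote from the enolisable position.

Step 8
Reactants: 9 racemic aryl vinyl carbinol; 15 (S)-7-(benzyloxy)-6-methylheptanal
Product: 16 tert-butyl 6-[(3S,4S,8S)-9-(benzyloxy)-4-formyl-8-methylnon-1-en-3-yl]-7-chloro-2,2-dimethyl-1,3-benzodioxole-4-carboxylate (1S,11S,16S)
Conditions: [Ir(cod)Cl]2 (3 mol %), (R)-5-(dinaphtho[2,1-d:1',2'-f][1,3,2]dioxaphosphepin-4-yl)-5H-dibenzo[b,f]azepine (12 mol %), (R)-2-{bis[3,5-bis(trifluoromethyl)phenyl](trimethylsilyloxy)methyl}pyrrolidine (15 mol %), (MeO)2P(O)OH (50 mol %), ClCH2CH2Cl, 25 °C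
Reagents that add atoms: none
Why: Stereodivergent dual catalysis (iridium-catalysed allylic substitution merged with enamine catalysis), established for linear aldehydes and racemic aryl vinyl carbinols: both enantiomers of 9 ionise, helped by the para oxygen O6, to one allyliridium complex that is attacked at its aryl-bearing terminus on the face fixed by the ligand (C1 = S), while the prolinol ether shields one face of the E-enamine of 15 (C11 = S).

Step 9
Reactants: 16 aldehyde (1S,11S,16S)
Product: 17 tert-butyl 6-[(3S,4S,8S)-9-(benzyloxy)-4-(hydroxymethyl)-8-methylnon-1-en-3-yl]-7-chloro-2,2-dimethyl-1,3-benzodioxole-4-carboxylate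
Conditions: NaBH4, MeOH, 0 °C (on the crude aldehyde)
Reagents that add atoms: none
Why: Borohydride reduction carried out at once removes the only epimerisable position (C11), and the ester, aryl chloride and alkene are inert.

Step 10
Reactants: 17 primary alcohol at C12
Product: 18 tert-butyl 6-[(3S,4S,8S)-9-(benzyloxy)-4-{[(tert-butyldimethylsilyl)oxy]methyl}-8-methylnon-1-en-3-yl]-7-chloro-2,2-dimethyl-1,3-benzodioxole-4-carboxylate
Conditions: TBSCl, imidazole, DMF, rt
Reagents that add atoms: tert-butyldimethylsilyl chloride, CC(C)(C)[Si](C)(C)Cl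
Why: Standard silylation; the silyl ether withstands borane, aqueous base, LiOMe and hydrosilane, where an acetate would not, and is later removed by fluoride without touching benzyl ether, acetonide or tert-butyl ester.

Step 11
Reactants: 18 silyl ether with terminal C2=C3 alkene
Product: 20 tert-butyl 6-[(3S,4S,8S)-9-(benzyloxy)-4-{[(tert-butyldimethylsilyl)oxy]methyl}-1-hydroxy-8-methylnonan-3-yl]-7-chloro-2,2-dimethyl-1,3-benzodioxole-4-carboxylate, via B-alkyl-9-BBN adduct 19 (not isolated)
Conditions: 9-BBN, THF, 0 °C to rt; H2O2, NaOH, 0 °C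
Reagents that add atoms: hydrogen peroxide, OO
Why: Anti-Markovnikov hydroboration–oxidation puts oxygen on terminal C3 of the only alkene present, which is why the C4a vinyl group is installed afterwards.

Step 12
Reactants: 20 chloroarene with C3 alcohol
Product: 21 tert-butyl 6-[(3S,4S,8S)-9-(benzyloxy)-4-{[(tert-butyldimethylsilyl)oxy]methyl}-1-hydroxy-8-methylnonan-3-yl]-7-ethenyl-2,2-dimethyl-1,3-benzodioxole-4-carboxylate
Conditions: vinyl-Bpin, Pd(OAc)2 (5 mol %), SPhos (10 mol %), K3PO4, toluene/H2O, 90 °C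
Reagents that add atoms: vinylboronic acid pinacol ester, C=CB1OC(C)(C)C(C)(C)O1
Why: Suzuki–Miyaura coupling; the chloride para to the ester is activated for oxidative addition, the dialkylbiarylphosphine copes with two ortho substituents, and working at the alcohol stage keeps any alkyl bromide away from zerovalent palladium and aqueous base.

Step 13
Reactants: 21 vinylarene with C3 alcohol
Product: 22 tert-butyl 6-[(3S,4S,8S)-9-(benzyloxy)-1-bromo-4-{[(tert-butyldimethylsilyl)oxy]methyl}-8-methylnonan-3-yl]-7-ethenyl-2,2-dimethyl-1,3-benzodioxole-4-carboxylate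
Conditions: CBr4, PPh3, 2,6-lutidine, CH2Cl2, 0 °C
Reagents that add atoms: carbon tetrabromide, BrC(Br)(Br)Br
Why: Appel reaction; near-neutral SN2 bromination of the unhindered primary alcohol leaves styrene, silyl ether, acetonide and esters untouched.

Step 14
Reactants: 22 C4a-vinyl arene with C3 bromide (1S,11S,16S)
Product: 23 tert-butyl (6S,9R)-6-[(2S,6S)-7-(benzyloxy)-1-[(tert-butyldimethylsilyl)oxy]-6-methylheptan-2-yl]-2,2,9-trimethyl-6,7,8,9-tetrahydronaphtho[1,2-d][1,3]dioxole-4-carboxylate (1S,4R,11S,16S)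
Conditions: Cu(OAc)2 (10 mol %), (R)-DTBM-SEGPHOS (11 mol %), (MeO)2MeSiH, LiOMe, THF, rt to 40 °C
Reagents that add atoms: none
Why: Cu(OAc)2, the bisphosphine and the silane generate a ligated copper hydride that adds syn and in the Markovnikov sense to the C4a vinyl group, sending hydrogen to the terminal carbon (the future C4 methyl) and copper to benzylic C4. The configured secondary alkylcopper then displaces the primary C3 bromide with retention at C4, and LiOMe turns the copper bromide into the alkoxide that the silane converts back to the hydride; this is the known CuH-catalysed enantioselective intramolecular hydroalkylation of bromide-tethered vinylarenes, which already delivers indanes, small carbocycles and six-membered heterocycles. Ring B closes in the 6-exo-tet mode by formation of C3–C4. C4 is fixed by the alkene face that the ligand selects, with C1, C11 and C16 as spectators, so the trans 1,4-relationship follows from the ligand antipode and not from the substrate. Hydrocupration must outrun reduction of the C–Br bond, and alkylation must outrun protonation of the alkylcopper. The substrate helps because the conjugated vinyl group is its only π-system, O5 is tied back in the five-membered acetonide so one flank stays open, the bromide is primary with an unbranched C2, and tert-butyl ester, silyl ether and benzyl ether are inert to LiOMe and silane.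

Step 15
Reactants: 23 protected tetralin
Product: 24 tert-butyl (6S,9R)-6-[(2S,6S)-7-(benzyloxy)-1-hydroxy-6-methylheptan-2-yl]-2,2,9-trimethyl-6,7,8,9-tetrahydronaphtho[1,2-d][1,3]dioxole-4-carboxylate
Conditions: Bu4NF, THF, 0 °C to rt
Reagents that add atoms: none
Why: Fluoride-mediated desilylation frees O12 only, since no other silicon group or fluoride-labile function is present.

Step 16
Reactants: 24 C12 alcohol
Product: 25 tert-butyl (6S,9R)-6-[(2S,6S)-1-acetoxy-7-(benzyloxy)-6-methylheptan-2-yl]-2,2,9-trimethyl-6,7,8,9-tetrahydronaphtho[1,2-d][1,3]dioxole-4-carboxylate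
Conditions: Ac2O, pyridine, DMAP (cat.), CH2Cl2, rt
Reagents that add atoms: acetic anhydride, CC(=O)OC(C)=O
Why: DMAP-catalysed acetylation of the only free hydroxyl group.

Step 17
Reactants: 25 acetate
Product: 26 (5R,8S)-8-[(2S,6S)-1-acetoxy-7-(benzyloxy)-6-methylheptan-2-yl]-3,4-dihydroxy-5-methyl-5,6,7,8-tetrahydronaphthalene-2-carboxylic acid
Conditions: CF3CO2H/CH2Cl2/H2O, 0 °C to rt, argon
Reagents that add atoms: none
Why: Acidolysis; the tert-butyl ester loses isobutene and the catechol acetonide is hydrolysed, the primary acetate and benzyl ether are stable at rt, and keeping O17 benzylated leaves no free alcohol to be trifluoroacetylated.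

Step 18
Reactants: 26 O17-benzyl ether of the target
Product: 27 target, (5R,8S)-8-[(2S,6S)-1-acetoxy-7-hydroxy-6-methylheptan-2-yl]-3,4-dihydroxy-5-methyl-5,6,7,8-tetrahydronaphthalene-2-carboxylic acid (1S,4R,11S,16S)
Conditions: H2 (1 atm), Pd/C, EtOAc/MeOH, rt
Reagents that add atoms: none
Why: Catalytic hydrogenolysis of the benzyl ether, which is a neutral last step that needs only filtration and touches no stereocentre.

Compound list
1 | 2,2-dimethyl-1,3-benzodioxole | CC1(C)Oc2ccccc2O1 | starting material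
2 | (2,2-dimethyl-1,3-benzodioxol-4-yl)lithium | [Li]c1cccc2OC(C)(C)Oc12 | intermediate
3 | 4-chloro-2,2-dimethyl-1,3-benzodioxole | Clc1cccc2OC(C)(C)Oc12 | intermediate
4 | (7-chloro-2,2-dimethyl-1,3-benzodioxol-4-yl)lithium | [Li]c1ccc(Cl)c2OC(C)(C)Oc12 | intermediate
5 | tert-butyl 7-chloro-2,2-dimethyl-1,3-benzodioxole-4-carboxylate | CC(C)(C)OC(=O)c1ccc(Cl)c2OC(C)(C)Oc12 | intermediate
6 | tert-butyl 6-bromo-7-chloro-2,2-dimethyl-1,3-benzodioxole-4-carboxylate | CC(C)(C)OC(=O)c1cc(Br)c(Cl)c2OC(C)(C)Oc12 | intermediate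
7 | acrolein | C=CC=O | starting material
8 | [7-(tert-butoxycarbonyl)-4-chloro-2,2-dimethyl-1,3-benzodioxol-5-yl]magnesium chloride | CC(C)(C)OC(=O)c1cc([Mg]Cl)c(Cl)c2OC(C)(C)Oc12 | intermediate
9 | tert-butyl 7-chloro-6-(1-hydroxyprop-2-en-1-yl)-2,2-dimethyl-1,3-benzodioxole-4-carboxylate (racemic) | CC(C)(C)OC(=O)c1cc(C(O)C=C)c(Cl)c2OC(C)(C)Oc12 | intermediate
10 | (R)-3-bromo-2-methylpropan-1-ol | BrC[C@H](C)CO | starting material
11 | (R)-[(3-bromo-2-methylpropoxy)methyl]benzene | BrC[C@H](C)COCc1ccccc1 | intermediate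
12 | 2-(3-chloropropyl)-1,3-dioxolane | ClCCCC1OCCO1 | starting material
13 | [3-(1,3-dioxolan-2-yl)propyl]magnesium chloride | Cl[Mg]CCCC1OCCO1 | intermediate
14 | (S)-2-[6-(benzyloxy)-5-methylhexyl]-1,3-dioxolane | C1COC(CCCC[C@H](C)COCc2ccccc2)O1 | intermediate
15 | (S)-7-(benzyloxy)-6-methylheptanal | O=CCCCC[C@H](C)COCc1ccccc1 | intermediate
16 | allylation product, C12 aldehyde (1S,11S,16S) | O=C[C@@H](CCC[C@H](C)COCc1ccccc1)[C@H](C=C)c1cc(C(=O)OC(C)(C)C)c2OC(C)(C)Oc2c1Cl | intermediate
17 | C12 alcohol (1S,11S,16S) | OC[C@@H](CCC[C@H](C)COCc1ccccc1)[C@H](C=C)c1cc(C(=O)OC(C)(C)C)c2OC(C)(C)Oc2c1Cl | intermediate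
18 | O12 tert-butyldimethylsilyl ether with C2=C3 alkene | CC(C)(C)[Si](C)(C)OC[C@@H](CCC[C@H](C)COCc1ccccc1)[C@H](C=C)c1cc(C(=O)OC(C)(C)C)c2OC(C)(C)Oc2c1Cl | intermediate
19 | C3 B-alkyl-9-borabicyclo[3.3.1]nonane adduct of 18 | CC(C)(C)[Si](C)(C)OC[C@@H](CCC[C@H](C)COCc1ccccc1)[C@H](CCB1C2CCCC1CCC2)c1cc(C(=O)OC(C)(C)C)c2OC(C)(C)Oc2c1Cl | intermediate
20 | C3 alcohol, C4a chloride | CC(C)(C)[Si](C)(C)OC[C@@H](CCC[C@H](C)COCc1ccccc1)[C@H](CCO)c1cc(C(=O)OC(C)(C)C)c2OC(C)(C)Oc2c1Cl | intermediate
21 | C3 alcohol, C4a vinyl | CC(C)(C)[Si](C)(C)OC[C@@H](CCC[C@H](C)COCc1ccccc1)[C@H](CCO)c1cc(C(=O)OC(C)(C)C)c2OC(C)(C)Oc2c1C=C | intermediate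
22 | C3 bromide, C4a vinyl (key-step precursor) | CC(C)(C)[Si](C)(C)OC[C@@H](CCC[C@H](C)COCc1ccccc1)[C@H](CCBr)c1cc(C(=O)OC(C)(C)C)c2OC(C)(C)Oc2c1C=C | intermediate
23 | protected tetralin (1S,4R,11S,16S) (key-step product) | CC(C)(C)[Si](C)(C)OC[C@@H](CCC[C@H](C)COCc1ccccc1)[C@@H]1CC[C@@H](C)c2c1cc(C(=O)OC(C)(C)C)c1OC(C)(C)Oc21 | intermediate
24 | tetralin with free C12 alcohol | OC[C@@H](CCC[C@H](C)COCc1ccccc1)[C@@H]1CC[C@@H](C)c2c1cc(C(=O)OC(C)(C)C)c1OC(C)(C)Oc21 | intermediate
25 | tetralin C12 acetate | CC(=O)OC[C@@H](CCC[C@H](C)COCc1ccccc1)[C@@H]1CC[C@@H](C)c2c1cc(C(=O)OC(C)(C)C)c1OC(C)(C)Oc21 | intermediate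
26 | catechol acid, O17 benzyl ether | CC(=O)OC[C@@H](CCC[C@H](C)COCc1ccccc1)[C@@H]1CC[C@@H](C)c2c1cc(C(=O)O)c(O)c2O | intermediate
27 | CNP0191669.1 | CC(=O)OC[C@@H](CCC[C@H](C)CO)[C@@H]1CC[C@@H](C)c2c1cc(C(=O)O)c(O)c2O | target

Total step count: 18. Longest linear sequence: 15 steps (steps 1–4 and 8–18, from 1).

Steps most likely to fail

Step 14. Hydrocupration of a vinyl group flanked on both sides may be slow. That would leave time for hydride reduction of the C–Br bond or for protonation of the alkylcopper, and a mismatched pairing of ligand and C1 could erode facial selectivity. The fallback sets out from 20, returns at 23, and closes ring B at the other benzylic bond, C4–C4a. An Appel reaction on 20 (CBr4, PPh3) gives the chloroarene primary bromide F1. Li2CuCl4-catalysed coupling with vinylmagnesium bromide in the cold lengthens the arm to the but-3-enyl chloroarene F2. An intramolecular Heck reaction of the aryl chloride (Pd2(dba)3, P(t-Bu)3, Cy2NMe, dioxane, 100 °C, 6-exo-trig) gives the 4-methylidene tetralin F3. Asymmetric hydrogenation with a chiral iridium phosphine–oxazoline catalyst ([Ir(cod)(t-Bu-PHOX)]BArF, H2, CH2Cl2), with the antipode chosen for 4R, then gives 23.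

Step 8. The ortho chlorine and the meta ester may retard ionisation of the carbinol. Slow turnover would let the α-branched aldehyde epimerise at C11 through its enamine, and diastereocontrol would suffer. The fallback sets out from 9 and 15, returns at 17, and forms C1–C11 by a sigmatropic rearrangement.
- Catalytic 1,3-transposition of the hydroxyl group of 9 (Ph3SiOReO3, Et2O, 0 °C) gives the conjugated (E)-allylic alcohol F4.
- Pinnick oxidation of 15 (NaClO2, NaH2PO4, 2-methylbut-2-ene) gives the heptanoic acid F5.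
- EDC/DMAP esterification joins them as the allylic ester F6.
- Treatment with a C2-symmetric 2-bromo-1,3-bis(arylsulfonyl)-4,5-diphenyl-1,3,2-diazaborolidine and a tertiary amine (−78 to −20 °C) triggers an enantioselective Ireland–Claisen rearrangement through a chair. Amine and solvent are chosen for the enolate geometry that leads to the anti product, and the boron reagent antipode is chosen for (1S,11S). This gives the pentenoic acid F7.
- Activation with i-BuOCOCl and N-methylmorpholine gives the isobutyl mixed anhydride F8, and NaBH4 reduction gives 17.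

Step 3. Substitution on a ring with two deactivating groups may be sluggish. Forcing it could lead to acid cleavage of the acetonide or tert-butyl ester, or to attack at C5. The fallback sets out from 5, returns at 6, and replaces electrophilic substitution by sterically governed C–H activation. Iridium-catalysed borylation ([Ir(OMe)(cod)]2, 4,4'-di-tert-butyl-2,2'-bipyridine, B2pin2, THF, 80 °C) takes the C–H beside the smaller chlorine rather than the one beside the tert-butyl ester and gives the C6 pinacol boronate F9. Bromodeboronation with CuBr2 in aqueous methanol then gives 6.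

Further compounds
F1 | step 14 | tert-butyl 6-[(3S,4S,8S)-9-(benzyloxy)-1-bromo-4-{[(tert-butyldimethylsilyl)oxy]methyl}-8-methylnonan-3-yl]-7-chloro-2,2-dimethyl-1,3-benzodioxole-4-carboxylate | CC(C)(C)[Si](C)(C)OC[C@@H](CCC[C@H](C)COCc1ccccc1)[C@H](CCBr)c1cc(C(=O)OC(C)(C)C)c2OC(C)(C)Oc2c1Cl
F2 | step 14 | tert-butyl 6-[(5S,6S,10S)-11-(benzyloxy)-6-{[(tert-butyldimethylsilyl)oxy]methyl}-10-methylundec-1-en-5-yl]-7-chloro-2,2-dimethyl-1,3-benzodioxole-4-carboxylate | CC(C)(C)[Si](C)(C)OC[C@@H](CCC[C@H](C)COCc1ccccc1)[C@H](CCC=C)c1cc(C(=O)OC(C)(C)C)c2OC(C)(C)Oc2c1Cl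
F3 | step 14 | tert-butyl (6S)-6-[(2S,6S)-7-(benzyloxy)-1-[(tert-butyldimethylsilyl)oxy]-6-methylheptan-2-yl]-2,2-dimethyl-9-methylidene-6,7,8,9-tetrahydronaphtho[1,2-d][1,3]dioxole-4-carboxylate | CC(C)(C)[Si](C)(C)OC[C@@H](CCC[C@H](C)COCc1ccccc1)[C@@H]1CCC(=C)c2c1cc(C(=O)OC(C)(C)C)c1OC(C)(C)Oc21
F4 | step 8 | tert-butyl 7-chloro-6-[(E)-3-hydroxyprop-1-en-1-yl]-2,2-dimethyl-1,3-benzodioxole-4-carboxylate | OC/C=C/c1cc(C(=O)OC(C)(C)C)c2OC(C)(C)Oc2c1Cl
F5 | step 8 | (S)-7-(benzyloxy)-6-methylheptanoic acid | OC(=O)CCCC[C@H](C)COCc1ccccc1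
F6 | step 8 | (E)-3-[7-(tert-butoxycarbonyl)-4-chloro-2,2-dimethyl-1,3-benzodioxol-5-yl]prop-2-en-1-yl (S)-7-(benzyloxy)-6-methylheptanoate | O=C(CCCC[C@H](C)COCc1ccccc1)OC/C=C/c1cc(C(=O)OC(C)(C)C)c2OC(C)(C)Oc2c1Cl
F7 | step 8 | (2S,3S)-2-[(S)-5-(benzyloxy)-4-methylpentyl]-3-[7-(tert-butoxycarbonyl)-4-chloro-2,2-dimethyl-1,3-benzodioxol-5-yl]pent-4-enoic acid | OC(=O)[C@@H](CCC[C@H](C)COCc1ccccc1)[C@H](C=C)c1cc(C(=O)OC(C)(C)C)c2OC(C)(C)Oc2c1Cl
F8 | step 8 | isobutyl carbonic mixed anhydride of F7 | CC(C)COC(=O)OC(=O)[C@@H](CCC[C@H](C)COCc1ccccc1)[C@H](C=C)c1cc(C(=O)OC(C)(C)C)c2OC(C)(C)Oc2c1Cl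
F9 | step 3 | tert-butyl 7-chloro-2,2-dimethyl-6-(4,4,5,5-tetramethyl-1,3,2-dioxaborolan-2-yl)-1,3-benzodioxole-4-carboxylate | CC(C)(C)OC(=O)c1cc(B2OC(C)(C)C(C)(C)O2)c(Cl)c2OC(C)(C)Oc12
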